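(The readings were computed on assumed constants; the scatter is artificial.)

the same everywhere: solid monomer 0.050 M

|  | protic impurity | initiator | remark | time |
|---|---|---|---|---|
| spring | 2.5 mM | 0.34 mol% | run made earlier |  |
| maple | 2.50 mM | 0.5 mol% |  | 12 h |
| birch | 5.00 mM | 0.5 mol% |  | 12 h |
| larch | 10.0 mM | 0.5 mol% |  | 12 h |

spring run (percent of the solid monomer charged)

| time / h | monomer in chains / % | solid monomer / % |
|---|---|---|
| 0.667 | 0 | 97.4 |
| 2.00 | 1.6 | 91.2 |
| 3.00 | 3.0 | 86.6 |
| 5.00 | 8.3 | 78.5 |
| 8.00 | 16.4 | 68.6 |

(standard deviation of a reading: 0.5 percentage points)

- as a solid, counted per litre of solution: solid monomer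
- the analysis behind the earlier runs scatters by 0.5 percentage points, standard deviation
- at the start none of the solid monomer is in solution
- "hardly changes" means that all values lie within two and a half points (for a concentration: within two and a half percent of the largest)
- no earlier run changes the charge of initiator; that part of a forecast is a guess
- no earlier run changes the charge of protic impurity; that part of a forecast is a guess

* amount of monomer in chains at the end, in percent of the solid monomer charged for maple, birch, larch, in this order
* the course of these numbers from the first flask to the last (falls, then rises / rises, then falls / rises all the way / falls all the way / hardly changes)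

**Reading the order.** Take the part of the charge that is neither solid nor in chains, free monomer, as the quantity to follow. In the spring run, chains gained 0.0270 /h of the charge between 5.00 h and 8.00 h, while free monomer averaged 14.1%. I therefore read the rate as first order in [free monomer], with a pseudo-first-order constant of 0.191 /h. For maple I scaled it by the square root of the initiator loadings, which is a guess, and got 0.232 /h.

**Slope and knee.** Spring's solid fell by 0.0465 /h at a mean free monomer of 4.90%, and by 0.0330 /h later. A straight line through these fell with a constant of 0.147 /h and gave a supply of 0.0537 /h into empty solution. So I drew maple's free monomer starting at that supply slope and its chains starting flat, with the knee at 2.64 h.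

**The level.** After the knee, free monomer stands at the standing level 14.2%, the supply divided by the sum of the two constants. Maple's chains then run straight at 0.0329 /h and reach 30.8% at 12.0 h. That leaves 55.0% as solid, so the line holds to the end. Spring's chains kept growing with impurity at 14.7 times its initiator, but no earlier run changes the impurity, so holding birch and larch near maple's figure was my own guess.

**The forecast.** The forecast differed from my guess: it gave 32%, 22% and 13%, falls all the way, and of its impurity part it said: “The impurity effect is a guess”.

**The flask.** Maple gave 31.5%, birch 30.9% and larch 29.8%: the row hardly changes. Growing radical stood at 9.75 × 10⁻⁹ M in maple and 9.75 × 10⁻⁹ M in larch at 12.0 h. Against my level of 14.2%, free monomer ended higher in maple at 14.7% and lower in larch at 13.7%. Carried to larch, my constant times that level gave 0.0329 /h, and larch's chains gained 0.0308 /h of the charge between 6.00 h and 12.0 h.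

    free monomer + initiating radical → growing radical + monomer in chains (k = 51000 /M/s)
    2 growing radical → dead chain (k = 2.40 × 10⁶ /M/s)
    protic impurity + free monomer → quenched substrate (k = 0.0670 /M/min)
    free monomer + growing radical → monomer in chains + growing radical, rate k4*[growing radical]*[free monomer] (k = 4.00 × 10⁵ /M/min)
    solid monomer ⇌ free monomer, rate k5*(cs5 - [free monomer]) while solid is left; crystals form when [free monomer] > cs5 (solubility = 33.0 mM, k = 0.00120 /min)
    initiator → 2 initiating radical (k = 5.70 × 10⁻⁵ /min)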